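**Retrosynthetic overview**
- The last two steps only unmask ring B: the benzyl group on its phenol and the neopentyl group on its sulfate are removed from the fully assembled ester.
- Feature used: ring A is a benzoate in which C1 carries the ester carbonyl, C2 and C4 carry OH, C6 carries the heptamethylene chain and C3 and C5 carry H. Oxygen sits on every second carbon, as in a folded 3,5,7-triketo ester, and the ester oxygen belongs to a hindered secondary carbinol.
- Key disconnection: the ester C–O bond and the aryl C1–C6 bond are cut together, giving a diketo-dioxinone (acylketene precursor that already carries the acetate) and the ring B secondary alcohol. Ring A is the only ring made; ring B is bought as 5-bromoresorcinol.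
- Diketo-dioxinone: 2,2,6-trimethyl-1,3-dioxin-4-one is C-acetylated, its dianion is added to (S)-9-acetoxydodecanal (from (S)-1,2-epoxypentane, oct-7-enyl Grignard, acetylation, ozonolysis), and the aldol is oxidised.
- Alcohol: 5-bromoresorcinol is benzylated and sulfated (neopentyl diester), then joined by B-alkyl Suzuki coupling to (S)-undec-10-en-4-ol (same epoxide, hex-5-enyl Grignard). Both (S) centres come from the epoxide.

Key step: step 11

Assumption: the target is handled as the free aryl hydrogen sulfate drawn, so the sodium salt formed on dealkylation is protonated in the work-up of step 13.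

**Route**

Step 1
Reactants: 1 5-bromoresorcinol (5-bromobenzene-1,3-diol)
Product: 2 3-(benzyloxy)-5-bromophenol
Conditions: BnBr (1.0 equiv), K2CO3 (1.0 equiv), acetone, reflux
Reagents that add atoms: benzyl bromide, BrCc1ccccc1
Why: Williamson etherification with one equivalent of benzyl bromide should give the mono-ether as the main product, separable by chromatography from the bis-ether and from recovered 1, which can be recycled.

Step 2
Reactants: 2 3-(benzyloxy)-5-bromophenol
Product: 4 3-(benzyloxy)-5-bromophenyl neopentyl sulfate, via sodium phenolate 3 (not isolated)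
Conditions: NaN(SiMe3)2, THF, −78 °C; then neopentyl chlorosulfate, −78 °C → rt
Reagents that add atoms: neopentyl chlorosulfate, CC(C)(C)COS(=O)(=O)Cl
Why: The phenoxide attacks sulfur of the chlorosulfate and displaces chloride (sulfurylation to a sulfate diester), and the neopentyl group is chosen because its hindered carbon should resist the bases and nucleophiles met before the last step.

Step 3
Reactants: 5 6-bromohex-1-ene; 6 (S)-1,2-epoxypentane
Product: 8 (S)-undec-10-en-4-ol, via hex-5-enylmagnesium bromide 7 (not isolated)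
Conditions: Mg, THF, rt; then CuI (10 mol%), 6, THF, −30 → 0 °C; aq. NH4Cl
Reagents that add atoms: none
Why: Copper-catalysed Grignard opening of a terminal epoxide is an SN2 attack at the unsubstituted carbon, so the stereocentre of 6 is not touched and keeps its (S) descriptor in 8; any cyclopentylmethyl isomer from radical closure during Grignard formation cannot be hydroborated and should be removed after step 4.

Step 4
Reactants: 8 (S)-undec-10-en-4-ol; 4 3-(benzyloxy)-5-bromophenyl neopentyl sulfate
Product: 10 (S)-3-(benzyloxy)-5-(8-hydroxyundecyl)phenyl neopentyl sulfate, via alkylborane 9 (not isolated)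
Conditions: 9-BBN-H (2.2 equiv), THF, 0 °C → rt; then 4, Pd(OAc)2 (3 mol%), SPhos (6 mol%), K3PO4·H2O (3 equiv), THF, 40 °C
Reagents that add atoms: none
Why: Anti-Markovnikov hydroboration followed by B-alkyl Suzuki–Miyaura coupling (oxidative addition of zerovalent palladium into the C–Br bond, transfer of the primary alkyl group from boron, reductive elimination) should join C11 of the chain to ring B, with excess borane covering the free hydroxyl and a nearly anhydrous phosphate base chosen to spare the sulfate diester.

Step 5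
Reactants: 11 8-bromooct-1-ene; 6 (S)-1,2-epoxypentane
Product: 13 (S)-tridec-12-en-4-ol, via oct-7-enylmagnesium bromide 12 (not isolated)
Conditions: Mg, THF, rt; then CuI (10 mol%), 6, THF, −30 → 0 °C; aq. NH4Cl
Reagents that add atoms: none
Why: The same copper-catalysed SN2 opening at the terminal epoxide carbon as in step 3 carries the (S) centre of 6 unchanged into the acetate-bearing chain.

Step 6
Reactants: 13 (S)-tridec-12-en-4-ol
Product: 14 (S)-tridec-12-en-4-yl acetate
Conditions: Ac2O, pyridine, DMAP (5 mol%), CH2Cl2, rt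
Reagents that add atoms: acetic anhydride, CC(=O)OC(C)=O
Why: DMAP-catalysed acylation takes place at oxygen with retention at carbon and installs the acetate of the target at the outset.

Step 7
Reactants: 14 (S)-tridec-12-en-4-yl acetate
Product: 16 (S)-12-oxododecan-4-yl acetate, via ozonide 15 (not isolated)
Conditions: O3, CH2Cl2, −78 °C; then PPh3, −78 °C → rt
Reagents that add atoms: ozone, O=[O+][O-]
Why: Ozonolysis (cycloaddition, Criegee rearrangement to the ozonide, reduction by the phosphine) cleaves the only alkene to the aldehyde and leaves the acetate untouched.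

Step 8
Reactants: 17 2,2,6-trimethyl-4H-1,3-dioxin-4-one
Product: 19 2,2-dimethyl-6-(2-oxopropyl)-4H-1,3-dioxin-4-one, via lithium dienolate 18 (not isolated)
Conditions: 17 (2.0 equiv), LiN(SiMe3)2 (2.0 equiv), THF, −78 °C; then AcCl (1.0 equiv), −78 °C; aq. HCl
Reagents that add atoms: acetyl chloride, CC(=O)Cl
Why: The lithium dienolate is C-acylated at its γ-carbon by acetyl chloride (vinylogous Claisen-type acylation), and the second equivalent of dienolate deprotonates the more acidic product so that it is not acylated again.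

Step 9
Reactants: 19 2,2-dimethyl-6-(2-oxopropyl)-4H-1,3-dioxin-4-one; 16 (S)-12-oxododecan-4-yl acetate
Product: 21 (4S)-15-(2,2-dimethyl-4-oxo-4H-1,3-dioxin-6-yl)-12-hydroxy-14-oxopentadecan-4-yl acetate (both C12 epimers), via dilithium dianion 20 (not isolated)
Conditions: LiN(iPr)2 (2.1 equiv), THF, −78 °C; then 16 (0.9 equiv), −78 °C; AcOH, −78 °C
Reagents that add atoms: none
Why: Double deprotonation gives a dianion whose last-formed terminal carbanion is the most nucleophilic site and should add to the aldehyde at −78 °C (dianion aldol addition) faster than it attacks or deprotonates the acetate; the new carbinol forms as both epimers, which is of no consequence because it is oxidised in step 10.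

Step 10
Reactants: 21 (4S)-15-(2,2-dimethyl-4-oxo-4H-1,3-dioxin-6-yl)-12-hydroxy-14-oxopentadecan-4-yl acetate
Product: 22 (S)-15-(2,2-dimethyl-4-oxo-4H-1,3-dioxin-6-yl)-12,14-dioxopentadecan-4-yl acetate
Conditions: Dess–Martin periodinane (1.2 equiv), CH2Cl2, 0 °C → rt
Reagents that add atoms: none
Why: Dess–Martin oxidation converts the secondary carbinol into the ketone under neutral, non-aqueous conditions that spare the base-sensitive dioxinone and the acetate, with the oxidant kept near one equivalent so that the activated methylene is not oxidised further.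

Step 11
Reactants: 22 (S)-15-(2,2-dimethyl-4-oxo-4H-1,3-dioxin-6-yl)-12,14-dioxopentadecan-4-yl acetate; 10 (S)-3-(benzyloxy)-5-(8-hydroxyundecyl)phenyl neopentyl sulfate
Product: 26 (S)-11-[3-(benzyloxy)-5-(neopentyloxysulfonyloxy)phenyl]undecan-4-yl 2-[(S)-8-acetoxyundecyl]-4,6-dihydroxybenzoate, via acylketene 23 (not isolated), via triketo ester 24 (not isolated), via cyclised carbinol 25 (not isolated)
Conditions: 22 (1.3 equiv), 10 (1.0 equiv), PhMe (0.1 M), 110 °C; then Et3N, CH2Cl2, rt; then TFA, CH2Cl2, 0 °C → rt
Reagents that add atoms: none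
Why: Heating 22 should trigger a retro-hetero-Diels–Alder loss of acetone to acylketene 23, whose ketene carbon is attacked by the hydroxyl of 10 to give the 3,5,7-triketo ester 24, so the ester C–O bond forms without activating a 2,6-disubstituted benzoic acid and without touching the C–O bond of the carbinol, which keeps its (S) configuration. Et3N then forms the enolate at C2 of 24 (the CH2 between the ester and the C3 ketone), which closes ring A by a 6-exo-trig aldol addition (6-enolexo through the ester enolate form) onto the C7 ketone that carries the chain, making the bond that becomes aryl C1–C6; carbinol 25 then loses water and tautomerises to the resorcinol on acid treatment. The closest known reaction type is the thermolysis of diketo-dioxinones in the presence of alcohols followed by aromatisation to resorcylate esters, a biomimetic polyketide aldol cyclisation. No lasting stereocentre is formed, since the carbinol carbon of 25 becomes aromatic, and both (S) centres are remote from every bond change. The step needs intermolecular O–H capture to beat internal capture of the ketene by the enol oxygen of its own 1,3-diketone (a 2-pyranone), which is secured by having the alcohol present at high concentration from the start and by the benzyl ether and sulfate diester leaving the carbinol as the only O–H nucleophile of 10. It also needs aldol closure to beat Claisen closure of C6 onto the ester, which the weak amine base, the higher acidity of the ester-flanked CH2 and the poor secondary alkoxide leaving group should ensure, while acetate, benzyl ether and neopentyl sulfate are inert to neutral toluene at 110 °C, Et3N and anhydrous TFA.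

Step 12
Reactants: 26 (S)-11-[3-(benzyloxy)-5-(neopentyloxysulfonyloxy)phenyl]undecan-4-yl 2-[(S)-8-acetoxyundecyl]-4,6-dihydroxybenzoate
Product: 27 (S)-11-[3-hydroxy-5-(neopentyloxysulfonyloxy)phenyl]undecan-4-yl 2-[(S)-8-acetoxyundecyl]-4,6-dihydroxybenzoate
Conditions: H2 (1 atm), Pd/C (10 wt% Pd on carbon), EtOAc, rt
Reagents that add atoms: none
Why: Hydrogenolysis cleaves only the benzylic C–O bond of the aryl benzyl ether, because the secondary alkyl benzoate, the acetate and the sulfate diester have no benzylic C–O bond or reducible group.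

Step 13
Reactants: 27 (S)-11-[3-hydroxy-5-(neopentyloxysulfonyloxy)phenyl]undecan-4-yl 2-[(S)-8-acetoxyundecyl]-4,6-dihydroxybenzoate
Product: 29 integracin D, via sodium sulfate salt 28 (not isolated)
Conditions: NaN3 (5 equiv), DMF, 70 °C; excess azide removed (C18 plug); then aq. HCl (1.0 equiv), 0 °C
Reagents that add atoms: none
Why: Azide, a small and weakly basic nucleophile, should displace the aryl sulfate monoanion from the neopentyl carbon by SN2 in warm DMF without touching the acetate, the benzoate or the phenols, and one equivalent of acid then protonates the sulfate to the form drawn.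

**Compound list**
1 | 5-bromoresorcinol | Oc1cc(O)cc(Br)c1 | starting material
2 | 3-(benzyloxy)-5-bromophenol | Oc1cc(Br)cc(OCc2ccccc2)c1 | intermediate
3 | sodium 3-(benzyloxy)-5-bromophenolate | [Na+].[O-]c1cc(Br)cc(OCc2ccccc2)c1 | intermediate
4 | 3-(benzyloxy)-5-bromophenyl neopentyl sulfate | CC(C)(C)COS(=O)(=O)Oc1cc(Br)cc(OCc2ccccc2)c1 | intermediate
5 | 6-bromohex-1-ene | C=CCCCCBr | starting material
6 | (S)-1,2-epoxypentane | CCC[C@H]1CO1 | starting material
7 | hex-5-enylmagnesium bromide | C=CCCCC[Mg]Br | intermediate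
8 | (S)-undec-10-en-4-ol | CCC[C@H](O)CCCCCC=C | intermediate
9 | (S)-11-(9-borabicyclo[3.3.1]nonan-9-yl)undecan-4-ol | CCC[C@H](O)CCCCCCCB1C2CCCC1CCC2 | intermediate
10 | (S)-3-(benzyloxy)-5-(8-hydroxyundecyl)phenyl neopentyl sulfate | CCC[C@H](O)CCCCCCCc1cc(OCc2ccccc2)cc(OS(=O)(=O)OCC(C)(C)C)c1 | intermediate
11 | 8-bromooct-1-ene | C=CCCCCCCBr | starting material
12 | oct-7-enylmagnesium bromide | C=CCCCCCC[Mg]Br | intermediate
13 | (S)-tridec-12-en-4-ol | CCC[C@H](O)CCCCCCCC=C | intermediate
14 | (S)-tridec-12-en-4-yl acetate | CCC[C@@H](CCCCCCCC=C)OC(C)=O | intermediate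
15 | (4S)-11-(1,2,4-trioxolan-3-yl)undecan-4-yl acetate (ozonide, both epimers at the ring carbon) | CCC[C@@H](CCCCCCCC1OCOO1)OC(C)=O | intermediate
16 | (S)-12-oxododecan-4-yl acetate | CCC[C@@H](CCCCCCCC=O)OC(C)=O | intermediate
17 | 2,2,6-trimethyl-4H-1,3-dioxin-4-one | CC1=CC(=O)OC(C)(C)O1 | starting material
18 | lithium 2,2-dimethyl-6-methylidene-6H-1,3-dioxin-4-olate | [Li+].C=C1C=C([O-])OC(C)(C)O1 | intermediate
19 | 2,2-dimethyl-6-(2-oxopropyl)-4H-1,3-dioxin-4-one | CC(=O)CC1=CC(=O)OC(C)(C)O1 | intermediate
20 | dilithium 2,2-dimethyl-6-(2-oxidoprop-2-en-1-ylidene)-6H-1,3-dioxin-4-olate | [Li+].[Li+].C=C([O-])C=C1C=C([O-])OC(C)(C)O1 | intermediate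
21 | (4S)-15-(2,2-dimethyl-4-oxo-4H-1,3-dioxin-6-yl)-12-hydroxy-14-oxopentadecan-4-yl acetate (both C12 epimers) | CCC[C@@H](CCCCCCCC(O)CC(=O)CC1=CC(=O)OC(C)(C)O1)OC(C)=O | intermediate
22 | (S)-15-(2,2-dimethyl-4-oxo-4H-1,3-dioxin-6-yl)-12,14-dioxopentadecan-4-yl acetate | CCC[C@@H](CCCCCCCC(=O)CC(=O)CC1=CC(=O)OC(C)(C)O1)OC(C)=O | intermediate
23 | (S)-12,14,16,18-tetraoxooctadec-17-en-4-yl acetate (acylketene) | CCC[C@@H](CCCCCCCC(=O)CC(=O)CC(=O)C=C=O)OC(C)=O | intermediate
24 | (S)-11-[3-(benzyloxy)-5-(neopentyloxysulfonyloxy)phenyl]undecan-4-yl (S)-15-acetoxy-3,5,7-trioxooctadecanoate | CCC[C@@H](CCCCCCCC(=O)CC(=O)CC(=O)CC(=O)O[C@@H](CCC)CCCCCCCc1cc(OCc2ccccc2)cc(OS(=O)(=O)OCC(C)(C)C)c1)OC(C)=O | intermediate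
25 | (S)-11-[3-(benzyloxy)-5-(neopentyloxysulfonyloxy)phenyl]undecan-4-yl 6-[(S)-8-acetoxyundecyl]-2,6-dihydroxy-4-oxocyclohex-1-ene-1-carboxylate (both epimers at ring C6) | CCC[C@@H](CCCCCCCC1(O)CC(=O)CC(O)=C1C(=O)O[C@@H](CCC)CCCCCCCc1cc(OCc2ccccc2)cc(OS(=O)(=O)OCC(C)(C)C)c1)OC(C)=O | intermediate
26 | (S)-11-[3-(benzyloxy)-5-(neopentyloxysulfonyloxy)phenyl]undecan-4-yl 2-[(S)-8-acetoxyundecyl]-4,6-dihydroxybenzoate | CCC[C@@H](CCCCCCCc1cc(O)cc(O)c1C(=O)O[C@@H](CCC)CCCCCCCc1cc(OCc2ccccc2)cc(OS(=O)(=O)OCC(C)(C)C)c1)OC(C)=O | intermediate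
27 | (S)-11-[3-hydroxy-5-(neopentyloxysulfonyloxy)phenyl]undecan-4-yl 2-[(S)-8-acetoxyundecyl]-4,6-dihydroxybenzoate | CCC[C@@H](CCCCCCCc1cc(O)cc(O)c1C(=O)O[C@@H](CCC)CCCCCCCc1cc(O)cc(OS(=O)(=O)OCC(C)(C)C)c1)OC(C)=O | intermediate
28 | integracin D sodium salt | [Na+].CCC[C@@H](CCCCCCCc1cc(O)cc(O)c1C(=O)O[C@@H](CCC)CCCCCCCc1cc(O)cc(OS(=O)(=O)[O-])c1)OC(C)=O | intermediate
29 | integracin D, (S)-11-[3-hydroxy-5-(sulfooxy)phenyl]undecan-4-yl 2-[(S)-8-acetoxyundecyl]-4,6-dihydroxybenzoate | CCC[C@@H](CCCCCCCc1cc(O)cc(O)c1C(=O)O[C@@H](CCC)CCCCCCCc1cc(O)cc(OS(=O)(=O)O)c1)OC(C)=O | target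

**Totals**
Total step count: 13.
Longest linear sequence: 8 steps (steps 5, 6, 7, 9, 10, 11, 12, 13).

**Three steps most likely to fail**

Step 11. The hindered secondary hydroxyl may add to the acylketene too slowly, so that the ketene is consumed by internal capture by its own enol oxygen or by self-condensation, and the aromatisation may stall at the carbinol stage unless conditions are used that endanger the acetate. Fallback, setting out from 22 and coming back at 26: the ester bond is made by SN2 at the carbinol carbon instead of by acyl transfer.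
- 22 is thermolysed (PhMe, 110 °C) with benzyl alcohol, an unhindered primary alcohol that should capture acylketene 23 quickly, to give benzyl (S)-15-acetoxy-3,5,7-trioxooctadecanoate F1.
- Et3N then TFA should close F1 to benzyl 6-[(S)-8-acetoxyundecyl]-2,6-dihydroxy-4-oxocyclohex-1-ene-1-carboxylate F2 and aromatise it to benzyl 2-[(S)-8-acetoxyundecyl]-4,6-dihydroxybenzoate F3.
- Hydrogenolysis (H2, Pd/C, EtOAc) of F3 gives 2-[(S)-8-acetoxyundecyl]-4,6-dihydroxybenzoic acid F4.
- In parallel, (R)-1,2-epoxypentane is opened with 7 as in step 3 to (R)-undec-10-en-4-ol F5, hydroborated to (R)-11-(9-borabicyclo[3.3.1]nonan-9-yl)undecan-4-ol F6, and coupled with 4 as in step 4 to (R)-3-(benzyloxy)-5-(8-hydroxyundecyl)phenyl neopentyl sulfate F7.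
- Mitsunobu esterification of F4 with F7 (PPh3, diisopropyl azodicarboxylate, THF, 0 °C → rt) should displace the activated hydroxyl with inversion, (R) to (S), and give 26. The carboxylic acid is much more acidic than the phenols and should react first, and the hindered acid is never used as an acyl electrophile.

Step 4. The sulfate diester may be lost under the basic coupling medium, by attack at sulfur or by solvolytic cleavage of the neopentyl C–O bond, before the slow alkyl transfer to palladium is complete. Fallback, setting out from 2 and 9 and coming back at 10: the sulfate is introduced only after the C–C bond is made.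
- Borane 9 is coupled with bromophenol 2 (Pd(OAc)2, SPhos, excess K3PO4·H2O, THF, 40 °C) to give (S)-3-(benzyloxy)-5-(8-hydroxyundecyl)phenol F8.
- One equivalent of NaN(SiMe3)2 at −78 °C should deprotonate only the far more acidic phenol, giving sodium (S)-3-(benzyloxy)-5-(8-hydroxyundecyl)phenolate F9.
- F9 is sulfurylated with neopentyl chlorosulfate as in step 2 to give 10.

Step 9. Proton transfer from the α-CH2 of the aldehyde or from the acetate to the strongly basic dianion, or transfer of the acetyl group to it, may compete with carbonyl addition. Fallback, setting out from 19 and coming back at 21: the C–C bond is made under Lewis acid instead of strong base.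
- Dianion 20 is quenched with Me3SiCl to give the bis-silyl dienol ether 2,2-dimethyl-4-(trimethylsilyloxy)-6-[2-(trimethylsilyloxy)prop-2-en-1-ylidene]-6H-1,3-dioxine F10.
- F10 is added to 16 in a Mukaiyama aldol reaction (BF3·OEt2, CH2Cl2, −78 °C), reacting at its terminal CH2 as related 1,3-bis(silyloxy)dienes do, and aqueous work-up removes the silyl groups to give 21. No strong base meets the aldehyde or the acetate.

**Further compounds**
F1 | step 11 | benzyl (S)-15-acetoxy-3,5,7-trioxooctadecanoate | CCC[C@@H](CCCCCCCC(=O)CC(=O)CC(=O)CC(=O)OCc1ccccc1)OC(C)=O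
F2 | step 11 | benzyl 6-[(S)-8-acetoxyundecyl]-2,6-dihydroxy-4-oxocyclohex-1-ene-1-carboxylate | CCC[C@@H](CCCCCCCC1(O)CC(=O)CC(O)=C1C(=O)OCc1ccccc1)OC(C)=O
F3 | step 11 | benzyl 2-[(S)-8-acetoxyundecyl]-4,6-dihydroxybenzoate | CCC[C@@H](CCCCCCCc1cc(O)cc(O)c1C(=O)OCc1ccccc1)OC(C)=O
F4 | step 11 | 2-[(S)-8-acetoxyundecyl]-4,6-dihydroxybenzoic acid | CCC[C@@H](CCCCCCCc1cc(O)cc(O)c1C(=O)O)OC(C)=O
F5 | step 11 | (R)-undec-10-en-4-ol | CCC[C@@H](O)CCCCCC=C
F6 | step 11 | (R)-11-(9-borabicyclo[3.3.1]nonan-9-yl)undecan-4-ol | CCC[C@@H](O)CCCCCCCB1C2CCCC1CCC2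
F7 | step 11 | (R)-3-(benzyloxy)-5-(8-hydroxyundecyl)phenyl neopentyl sulfate | CCC[C@@H](O)CCCCCCCc1cc(OCc2ccccc2)cc(OS(=O)(=O)OCC(C)(C)C)c1
F8 | step 4 | (S)-3-(benzyloxy)-5-(8-hydroxyundecyl)phenol | CCC[C@H](O)CCCCCCCc1cc(O)cc(OCc2ccccc2)c1
F9 | step 4 | sodium (S)-3-(benzyloxy)-5-(8-hydroxyundecyl)phenolate | [Na+].CCC[C@H](O)CCCCCCCc1cc([O-])cc(OCc2ccccc2)c1
F10 | step 9 | 2,2-dimethyl-4-(trimethylsilyloxy)-6-[2-(trimethylsilyloxy)prop-2-en-1-ylidene]-6H-1,3-dioxine | C=C(O[Si](C)(C)C)C=C1C=C(O[Si](C)(C)C)OC(C)(C)O1
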